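**Retrosynthetic overview**
- The depside ester C(=O)–OAr is cut last, giving a 2,4-dimethoxy-6-(2-oxoheptyl)benzoic acid (ketone masked as a dioxolane) and benzyl 4-hydroxy-2-methoxy-6-pentylbenzoate; ketal hydrolysis and hydrogenolysis finish the route.
- Key C–C bond: the ArCH2–C(=O) bond, made by a crossed Claisen-type condensation of the lateral lithium dienolate of methyl 2,4-dimethoxy-6-methylbenzoate with the Weinreb amide of hexanoic acid.
- The toluate comes from 3,5-dimethoxytoluene (Vilsmeier, Pinnick, MeI).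
- The phenol ring is built by Michael addition of dimethyl malonate to (E)-non-3-en-2-one with Dieckmann closure, then aromatised and differentiated (4-OBn, 2-OMe, saponification, H2, selective CO2Bn).
- Ring order: the acid ring is bought aromatic; the phenol ring is the only ring constructed (step 8, aromatised in step 9); the dioxolane is a temporary ring (formed step 6, opened step 16).

Assumption: the target has no stereocentre, so no enantiocontrol is needed (racemic 15–17 lose their stereocentres on aromatisation); salts that are only the deprotonated form of a listed compound are not numbered separately.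

**Step 1**
Reactants: 1 3,5-dimethoxytoluene
Product: 3 2,4-dimethoxy-6-methylbenzaldehyde, via iminium salt 2 (not isolated)
Conditions: POCl3, DMF, 0 → 60 °C; then ice/H2O
Reagents that add atoms: N,N-dimethylformamide CN(C)C=O; water O
Why: Vilsmeier–Haack formylation goes to the ring position ortho to methyl and ortho/para to the two methoxy groups, because the position between the two methoxy groups is more hindered.

**Step 2**
Reactants: 3 2,4-dimethoxy-6-methylbenzaldehyde
Product: 4 2,4-dimethoxy-6-methylbenzoic acid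
Conditions: NaClO2, NaH2PO4, 2-methylbut-2-ene, t-BuOH/H2O, rt
Reagents that add atoms: sodium chlorite [Na+].[O-]Cl=O
Why: Pinnick oxidation converts the aldehyde to the acid while 2-methylbut-2-ene scavenges HOCl, so the electron-rich ring is not chlorinated.

**Step 3**
Reactants: 4 2,4-dimethoxy-6-methylbenzoic acid
Product: 5 methyl 2,4-dimethoxy-6-methylbenzoate
Conditions: MeI, K2CO3, DMF, rt
Reagents that add atoms: iodomethane CI
Why: SN2 O-alkylation of the carboxylate is not slowed by the two ortho substituents because the new bond forms at the methyl carbon of MeI.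

**Step 4**
Reactants: 6 hexanoyl chloride
Product: 7 N-methoxy-N-methylhexanamide
Conditions: MeNHOMe·HCl, K2CO3, H2O/CH2Cl2, 0 °C → rt
Reagents that add atoms: N,O-dimethylhydroxylamine hydrochloride CNOC.Cl
Why: Schotten–Baumann N-acylation gives the Weinreb amide, whose chelated adduct later prevents over-addition.

**Step 5 (key step)**
Reactants: 5 methyl 2,4-dimethoxy-6-methylbenzoate; 7 N-methoxy-N-methylhexanamide
Product: 10 methyl 2,4-dimethoxy-6-(2-oxoheptyl)benzoate, via lithiated toluate 8 (not isolated), via tetrahedral lithium adduct 9 (not isolated)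
Conditions: LDA (2.1 equiv), THF, −78 °C; then 7, −78 °C; sat. NH4Cl quench at −78 °C
Reagents that add atoms: none
Why: Crossed Claisen-type condensation in which LDA forms the ester-stabilised lateral dienolate of the toluate and the Weinreb amide C-acylates it, the chelated adduct releasing the ketone only on cold quench so that double addition and isocoumarin closure are avoided; no stereocentre is formed.

**Step 6**
Reactants: 10 methyl 2,4-dimethoxy-6-(2-oxoheptyl)benzoate
Product: 11 methyl 2,4-dimethoxy-6-[(2-pentyl-1,3-dioxolan-2-yl)methyl]benzoate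
Conditions: TMSOCH2CH2OTMS, TMSOTf (cat.), CH2Cl2, −78 → −20 °C; pyridine quench
Reagents that add atoms: 1,2-bis(trimethylsilyloxy)ethane C[Si](C)(C)OCCO[Si](C)(C)C
Why: Noyori ketalisation runs cold and almost neutral, so the ketone is protected before it can enol-lactonise onto the ester.

**Step 7**
Reactants: 11 methyl 2,4-dimethoxy-6-[(2-pentyl-1,3-dioxolan-2-yl)methyl]benzoate
Product: 12 2,4-dimethoxy-6-[(2-pentyl-1,3-dioxolan-2-yl)methyl]benzoic acid
Conditions: KOH, DMSO/H2O, 90 °C; then cold 1 M HCl to pH 4, immediate extraction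
Reagents that add atoms: potassium hydroxide [K+].[OH-]
Why: Saponification of the hindered methyl benzoate needs hot KOH in aqueous DMSO, and the dioxolane is inert to base and survives a brief cold acidification.

**Step 8**
Reactants: 13 dimethyl malonate; 14 (E)-non-3-en-2-one
Product: 16 methyl 2-hydroxy-4-oxo-6-pentylcyclohex-2-ene-1-carboxylate, via Michael adduct 15 (not isolated)
Conditions: NaOMe, MeOH, reflux; then cold aq. HCl to pH 4
Reagents that add atoms: none
Why: Michael addition of the malonate anion to the enone is followed in the same pot by Dieckmann (intramolecular Claisen) closure of the methyl-ketone enolate onto an ester, driven by the stable 1,3-dione enolate; the racemic stereocentres are destroyed in step 9.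

**Step 9**
Reactants: 16 methyl 2-hydroxy-4-oxo-6-pentylcyclohex-2-ene-1-carboxylate
Product: 18 methyl 2,4-dihydroxy-6-pentylbenzoate, via bromo-dione 17 (not isolated)
Conditions: Br2 (1.0 equiv), DMF, 0 °C; then 80 °C
Reagents that add atoms: none
Why: Bromination–dehydrobromination aromatisation, in which the enolised 1,3-dione is C-brominated and loses HBr on warming to give the resorcinol ester.

**Step 10**
Reactants: 18 methyl 2,4-dihydroxy-6-pentylbenzoate
Product: 19 methyl 4-(benzyloxy)-2-hydroxy-6-pentylbenzoate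
Conditions: BnBr (1.05 equiv), K2CO3, acetone, reflux
Reagents that add atoms: benzyl bromide BrCc1ccccc1
Why: Williamson etherification is selective for the more acidic, non-chelated 4-OH because the 2-OH is hydrogen-bonded to the ester carbonyl.

**Step 11**
Reactants: 19 methyl 4-(benzyloxy)-2-hydroxy-6-pentylbenzoate
Product: 20 methyl 4-(benzyloxy)-2-methoxy-6-pentylbenzoate
Conditions: MeI (excess), K2CO3, DMF, 60 °C
Reagents that add atoms: iodomethane CI
Why: Williamson methylation of the remaining chelated phenol succeeds under more forcing conditions.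

**Step 12**
Reactants: 20 methyl 4-(benzyloxy)-2-methoxy-6-pentylbenzoate
Product: 21 4-(benzyloxy)-2-methoxy-6-pentylbenzoic acid
Conditions: KOH, DMSO/H2O, 90 °C; then aq. HCl
Reagents that add atoms: potassium hydroxide [K+].[OH-]
Why: Saponification of the hindered ester proceeds in hot KOH/DMSO, the ethers are base-stable and the 2,4-dialkoxy acid does not decarboxylate.

**Step 13**
Reactants: 21 4-(benzyloxy)-2-methoxy-6-pentylbenzoic acid
Product: 22 4-hydroxy-2-methoxy-6-pentylbenzoic acid
Conditions: H2 (1 atm), 10% Pd/C, EtOAc, rt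
Reagents that add atoms: none
Why: Catalytic hydrogenolysis cleaves the benzyl ether cleanly and touches nothing else.

**Step 14**
Reactants: 22 4-hydroxy-2-methoxy-6-pentylbenzoic acid
Product: 23 benzyl 4-hydroxy-2-methoxy-6-pentylbenzoate
Conditions: BnBr (1.0 equiv), KHCO3 (1.1 equiv), DMF, rt
Reagents that add atoms: benzyl bromide BrCc1ccccc1
Why: Chemoselective SN2 esterification, since bicarbonate deprotonates only the carboxylic acid and the carboxylate rather than the phenol is benzylated.

**Step 15**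
Reactants: 12 2,4-dimethoxy-6-[(2-pentyl-1,3-dioxolan-2-yl)methyl]benzoic acid; 23 benzyl 4-hydroxy-2-methoxy-6-pentylbenzoate
Product: 25 benzyl 4-({2,4-dimethoxy-6-[(2-pentyl-1,3-dioxolan-2-yl)methyl]benzoyl}oxy)-2-methoxy-6-pentylbenzoate, via O-acylisourea 24 (not isolated)
Conditions: DCC, DMAP, CH2Cl2, 0 °C → rt
Reagents that add atoms: none
Why: Steglich esterification, in which DCC activates the acid and DMAP transfers the acyl group to the unhindered phenol under neutral conditions that leave the ketal and benzyl ester alone.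

**Step 16**
Reactants: 25 benzyl 4-({2,4-dimethoxy-6-[(2-pentyl-1,3-dioxolan-2-yl)methyl]benzoyl}oxy)-2-methoxy-6-pentylbenzoate
Product: 26 benzyl 4-{[2,4-dimethoxy-6-(2-oxoheptyl)benzoyl]oxy}-2-methoxy-6-pentylbenzoate
Conditions: 1 M aq. HCl, THF, rt (stopped at full conversion)
Reagents that add atoms: water O
Why: Mild acid-catalysed ketal hydrolysis frees the ketone while the aryl and benzyl esters are stable to dilute acid at room temperature.

**Step 17**
Reactants: 26 benzyl 4-{[2,4-dimethoxy-6-(2-oxoheptyl)benzoyl]oxy}-2-methoxy-6-pentylbenzoate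
Product: 27 4-{[2,4-dimethoxy-6-(2-oxoheptyl)benzoyl]oxy}-2-methoxy-6-pentylbenzoic acid (target)
Conditions: H2 (1 atm), 10% Pd/C, EtOAc, rt
Reagents that add atoms: none
Why: Neutral hydrogenolysis of the benzyl ester frees the acid without touching the depside ester or the dialkyl ketone, and avoids base that would trigger isocoumarin closure.

**Compound list**
1 | 3,5-dimethoxytoluene | Cc1cc(OC)cc(OC)c1 | starting material
2 | [(2,4-dimethoxy-6-methylphenyl)methylidene]dimethylammonium dichlorophosphate | Cc1cc(OC)cc(OC)c1C=[N+](C)C.[O-]P(=O)(Cl)Cl | intermediate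
3 | 2,4-dimethoxy-6-methylbenzaldehyde | Cc1cc(OC)cc(OC)c1C=O | intermediate
4 | 2,4-dimethoxy-6-methylbenzoic acid | Cc1cc(OC)cc(OC)c1C(=O)O | intermediate
5 | methyl 2,4-dimethoxy-6-methylbenzoate | Cc1cc(OC)cc(OC)c1C(=O)OC | intermediate
6 | hexanoyl chloride | CCCCCC(=O)Cl | starting material
7 | N-methoxy-N-methylhexanamide | CCCCCC(=O)N(C)OC | intermediate
8 | methyl 2-(lithiomethyl)-4,6-dimethoxybenzoate (lateral lithium dienolate) | [Li]Cc1cc(OC)cc(OC)c1C(=O)OC | intermediate
9 | lithium alkoxide adduct of 8 with 7 (N,O-chelated tetrahedral intermediate) | CCCCCC(O[Li])(Cc1cc(OC)cc(OC)c1C(=O)OC)N(C)OC | intermediate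
10 | methyl 2,4-dimethoxy-6-(2-oxoheptyl)benzoate | CCCCCC(=O)Cc1cc(OC)cc(OC)c1C(=O)OC | intermediate
11 | methyl 2,4-dimethoxy-6-[(2-pentyl-1,3-dioxolan-2-yl)methyl]benzoate | CCCCCC1(Cc2cc(OC)cc(OC)c2C(=O)OC)OCCO1 | intermediate
12 | 2,4-dimethoxy-6-[(2-pentyl-1,3-dioxolan-2-yl)methyl]benzoic acid | CCCCCC1(Cc2cc(OC)cc(OC)c2C(=O)O)OCCO1 | intermediate
13 | dimethyl malonate | COC(=O)CC(=O)OC | starting material
14 | (E)-non-3-en-2-one | CCCCC/C=C/C(C)=O | starting material
15 | dimethyl 2-(2-oxononan-4-yl)propanedioate (racemic) | CCCCCC(CC(C)=O)C(C(=O)OC)C(=O)OC | intermediate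
16 | methyl 2-hydroxy-4-oxo-6-pentylcyclohex-2-ene-1-carboxylate (racemic, enol form of the 1,3-dione) | CCCCCC1CC(=O)C=C(O)C1C(=O)OC | intermediate
17 | methyl 3-bromo-2-hydroxy-4-oxo-6-pentylcyclohex-2-ene-1-carboxylate (racemic) | CCCCCC1CC(=O)C(Br)=C(O)C1C(=O)OC | intermediate
18 | methyl 2,4-dihydroxy-6-pentylbenzoate (methyl olivetolate) | CCCCCc1cc(O)cc(O)c1C(=O)OC | intermediate
19 | methyl 4-(benzyloxy)-2-hydroxy-6-pentylbenzoate | CCCCCc1cc(OCc2ccccc2)cc(O)c1C(=O)OC | intermediate
20 | methyl 4-(benzyloxy)-2-methoxy-6-pentylbenzoate | CCCCCc1cc(OCc2ccccc2)cc(OC)c1C(=O)OC | intermediate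
21 | 4-(benzyloxy)-2-methoxy-6-pentylbenzoic acid | CCCCCc1cc(OCc2ccccc2)cc(OC)c1C(=O)O | intermediate
22 | 4-hydroxy-2-methoxy-6-pentylbenzoic acid | CCCCCc1cc(O)cc(OC)c1C(=O)O | intermediate
23 | benzyl 4-hydroxy-2-methoxy-6-pentylbenzoate | CCCCCc1cc(O)cc(OC)c1C(=O)OCc1ccccc1 | intermediate
24 | O-acylisourea of 12 with DCC | CCCCCC1(Cc2cc(OC)cc(OC)c2C(=O)OC(=NC2CCCCC2)NC2CCCCC2)OCCO1 | intermediate
25 | benzyl 4-({2,4-dimethoxy-6-[(2-pentyl-1,3-dioxolan-2-yl)methyl]benzoyl}oxy)-2-methoxy-6-pentylbenzoate | CCCCCC1(Cc2cc(OC)cc(OC)c2C(=O)Oc2cc(CCCCC)c(C(=O)OCc3ccccc3)c(OC)c2)OCCO1 | intermediate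
26 | benzyl 4-{[2,4-dimethoxy-6-(2-oxoheptyl)benzoyl]oxy}-2-methoxy-6-pentylbenzoate | CCCCCC(=O)Cc1cc(OC)cc(OC)c1C(=O)Oc1cc(CCCCC)c(C(=O)OCc2ccccc2)c(OC)c1 | intermediate
27 | 4-{[2,4-dimethoxy-6-(2-oxoheptyl)benzoyl]oxy}-2-methoxy-6-pentylbenzoic acid | CCCCCC(=O)Cc1cc(OC)cc(OC)c1C(=O)Oc1cc(CCCCC)c(C(=O)O)c(OC)c1 | target

**Totals**
Total step count: 17. Longest linear sequence: 10 steps (8 → 14, then 15 → 17).

**Three steps most likely to fail**

Step 5 may suffer from self-condensation of the toluate anion, enolisation of the amide or closure to an isocoumarin. The fallback sets out from 5 and returns at 10. The same anion (LDA, THF, −78 °C) is added to hexanal in an aldol-type addition that closes on warming to racemic 6,8-dimethoxy-3-pentylisochroman-1-one F1. KOH in aqueous MeOH opens the lactone to potassium 2-(2-hydroxyheptyl)-4,6-dimethoxybenzoate F2. After evaporation, MeI in DMF methylates the carboxylate to racemic methyl 2-(2-hydroxyheptyl)-4,6-dimethoxybenzoate F3, which is oxidised at once with Dess–Martin periodinane to 10.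

Step 6 may lose material to enol-lactonisation before the ketal forms. The fallback sets out from 10 and returns at 26. Ethane-1,2-dithiol with BF3·OEt2 (CH2Cl2, 0 °C) gives methyl 2,4-dimethoxy-6-[(2-pentyl-1,3-dithiolan-2-yl)methyl]benzoate F4. KOH in aqueous DMSO gives 2,4-dimethoxy-6-[(2-pentyl-1,3-dithiolan-2-yl)methyl]benzoic acid F5. DCC/DMAP coupling with 23 gives benzyl 4-({2,4-dimethoxy-6-[(2-pentyl-1,3-dithiolan-2-yl)methyl]benzoyl}oxy)-2-methoxy-6-pentylbenzoate F6. HgCl2/CaCO3 in aqueous MeCN then unmasks the ketone to 26, which must be freed of sulfur and mercury traces before the Pd step 17.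

Step 15 may stall at the N-acylurea because the acid is 2,6-disubstituted. The fallback sets out from 12 and returns at 25. Cyanuric fluoride and pyridine in CH2Cl2 convert 12 into 2,4-dimethoxy-6-[(2-pentyl-1,3-dioxolan-2-yl)methyl]benzoyl fluoride F7, a compact HCl-free acyl donor that spares the ketal. F7 acylates the sodium phenoxide of 23 (NaH, THF, 0 °C → rt) to give 25.

**Further compounds**
F1 | step 5 | 6,8-dimethoxy-3-pentylisochroman-1-one (racemic) | CCCCCC1Cc2cc(OC)cc(OC)c2C(=O)O1
F2 | step 5 | potassium 2-(2-hydroxyheptyl)-4,6-dimethoxybenzoate (racemic) | CCCCCC(O)Cc1cc(OC)cc(OC)c1C(=O)[O-].[K+]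
F3 | step 5 | methyl 2-(2-hydroxyheptyl)-4,6-dimethoxybenzoate (racemic) | CCCCCC(O)Cc1cc(OC)cc(OC)c1C(=O)OC
F4 | step 6 | methyl 2,4-dimethoxy-6-[(2-pentyl-1,3-dithiolan-2-yl)methyl]benzoate | CCCCCC1(Cc2cc(OC)cc(OC)c2C(=O)OC)SCCS1
F5 | step 6 | 2,4-dimethoxy-6-[(2-pentyl-1,3-dithiolan-2-yl)methyl]benzoic acid | CCCCCC1(Cc2cc(OC)cc(OC)c2C(=O)O)SCCS1
F6 | step 6 | benzyl 4-({2,4-dimethoxy-6-[(2-pentyl-1,3-dithiolan-2-yl)methyl]benzoyl}oxy)-2-methoxy-6-pentylbenzoate | CCCCCC1(Cc2cc(OC)cc(OC)c2C(=O)Oc2cc(CCCCC)c(C(=O)OCc3ccccc3)c(OC)c2)SCCS1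
F7 | step 15 | 2,4-dimethoxy-6-[(2-pentyl-1,3-dioxolan-2-yl)methyl]benzoyl fluoride | CCCCCC1(Cc2cc(OC)cc(OC)c2C(F)=O)OCCO1
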